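Partner B starts the closed flask, amber, by going 1.36 times as fast to open intermediate as to second intermediate, so both intermediates grow side by side while the joining step consumes them in pairs.

    substrate + partner B → open intermediate (k1 = 15 M⁻¹ s⁻¹)
    partner B + partner A → second intermediate (k2 = 5.5 M⁻¹ s⁻¹)
    open intermediate + second intermediate → target (k3 = 120 M⁻¹ s⁻¹)
    target ⇌ isomer of the product (K4 = 1.3, k4 = 0.095 s⁻¹)
    partner B + protic impurity → quenched reagent (k5 = 54 M⁻¹ s⁻¹)

common to all: partner A 2.00 equiv; protic impurity 3.00 mM
- red: substrate 10 mM; partner B 1.50 equiv; a single well-mixed tank run continuously and read at steady state, 3.0 s in it on average
- blue: substrate 10 mM; partner B 1.50 equiv (fed, over 2.40 s); all but partner B at the start; partner B goes in evenly over 2.40 s, the run ends at 3.0 s; time 3.0 s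
- grey: substrate 10 mM (fed, over 2.40 s); partner B 1.50 equiv; all but substrate at the start; substrate goes in evenly over 2.40 s, the run ends at 3.0 s; time 3.0 s
- amber: substrate 10 mM; partner B 1.50 equiv; everything together in a closed stirred flask, run for 3.0 s; time 3.0 s

- the stated concentrations are those of everything mixed, before any reaction; amounts are the same in each set-up
- the feed brings no volume worth counting
- run time (blue): 3.0 s

1. the set-up with the highest amount of open intermediate at the outlet or at the end, in percent of the substrate put in ("none" if the first two lie within 2 percentage points) (red / blue / grey / amber / none)
2. amount of open intermediate at the outlet or at the end, in percent of the substrate put in, red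
3. amount of open intermediate at the outlet or at the end, in percent of the substrate put in, blue
4. amount of open intermediate at the outlet or at the end, in percent of the substrate put in, grey
5. amount of open intermediate at the outlet or at the end, in percent of the substrate put in, amber

Two chemists dispute this. The first holds that open intermediate follows how much partner B the substrate has met, which favours amber. The second holds that it follows what the joining step spares, which favours blue, where dosing keeps c(second intermediate) low.

My own reckoning gives each view its number. With substrate, partner A and protic impurity held at their charge, partner B decays by a pseudo-first-order constant of 0.422 s⁻¹. I replace its curve by its mean: the area under c(partner B) is what went in less what stands, divided by that constant. Multiplying by the rate constant of the substrate's step gives 0.383 for amber. This number is the exposure, the rate constant of the substrate's step times the time-mean of c(partner B) times the time. In blue, the same reckoning puts partner B at 7.32 mM at the end, so the exposure comes to 0.273.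

One minus exp(−exposure) is my estimate of the share of substrate turned: 31.8 % in amber and 23.9 % in blue. For the second chemist, I let both intermediates rise in a line, so the mean of their product is a third of the final product. The estimate for the joining step is then 8.90 % of the substrate in amber and 5.02 % in blue. By these estimates dosing saves 3.9 percentage points of loss but costs more than that in turnover, 7.9 points. I commit to 22.9 % for amber and 18.9 % for blue, and leave red and grey unreckoned.

The forecast takes the first chemist's side and names amber, with red 17.7 %, blue 21.6 %, grey 16.5 % and amber 24.7 %, on the ground that “substrate and partner B meet at full strength early”. Its amber stands above mine, and so does its blue.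

The simulation gives red 17.7 %, blue 21.4 %, grey 16.0 % and amber 24.8 %, so amber leads. In amber, partner B stands at 42 % of its charge at 3.00 s, above the 28.2 % of the replaced curve. The substrate left, 65 %, reads as an exposure of 0.431 against my 0.383. The second chemist's region is late: at 30.0 s blue holds 6.32 %, more than amber's 6.04 %, and the two lie within 2 points.

A neighbour of amber charged with 5.00 equiv of partner A has the constant 0.587 s⁻¹ and an exposure of 0.317. My estimate is then 27.2 % of the substrate turned and 16.3 % of it lost to the joining step, which leaves 10.9 %. The computed flask holds 13.4 %.

All constants come from no measurement; the flask was simulated.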